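At 100 °C the X of Thursday's run climbs briskly and then slows well before 4.0 min, so time is the thing to watch.

| flask | Z | G | L | temperature | remark | time |
|---|---|---|---|---|---|---|
| Thursday's | 5 mM | 7.5 mM | 5 mM | 100 °C | run made earlier |  |
| Saturday's | 5 mM | 11 mM | 5 mM | 100 °C | run made earlier |  |
| theta | 5.0 mM | 7.50 mM (fed, over 3.0 min) | 5.00 mM | 100 °C | all else is in the flask from the start; the feed brings no volume worth counting | 4.0 min |
| alpha | 5.0 mM | 7.50 mM | 5.00 mM | 100 °C | everything together at the start | 4.0 min |
| zeta | 5.0 mM (fed, over 3.0 min) | 7.50 mM | 5.00 mM | 100 °C | all else is in the flask from the start; the feed brings no volume worth counting | 4.0 min |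
| delta | 5.0 mM (fed, over 3.0 min) | 7.50 mM | 5.00 mM |  | the addition at 60 °C, then warmed to 100 °C; the feed brings no volume worth counting | 4.0 min |

- Thursday's (time / min: X / %): 0.333: 2.2; 0.500: 4.6; 0.833: 7.5; 1.33: 10.3; 2.50: 11.8; 4.00: 13.5
- Saturday's (time / s: X / %): 10.0: 1.4; 15.0: 2.8; 25.0: 5.6; 40.0: 7.5; 50.0: 10.0

(readings scatter by 0.5 percentage points)

- the earlier runs do not show what temperature does; that part of a forecast is a guess

1. the best flask by amount of X, in percent of the Z charged; "all alike" if 1.5 percentage points covers them all (theta / alpha / zeta / delta / all alike)
2. amount of X at the end, in percent of the Z charged, theta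
3. amount of X at the end, in percent of the Z charged, alpha
4. amount of X at the end, in percent of the Z charged, zeta
5. amount of X at the end, in percent of the Z charged, delta

Between its first and fourth readings, Thursday's X climbs at 0.0812 /min, as a fraction of the Z charge. Saturday's X, with 1.47 times the G, climbs between its first and last readings at 0.129 /min, a slope 1.59 times Thursday's and so roughly in step with the G charged. Thursday's last reading divided by the first rate is 1.66 min. Call this the working life of the G charge: the time for which that early slope would have to last to give that X. It is a reading and carries the scatter.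

Two views part here. The first, which is the forecast's, takes as likeliest “a reversible step held back by L”, though it does not exclude a loss of G, and feeding then delays the approach. It gives theta 11.3%, alpha 13.3%, zeta 10.8%, delta 9%, with alpha best.

The second view, my own, says G fades over its working life whether Z is there or not. Zeta's Z takes 3.0 min to arrive, longer than that life, so its G ages while waiting. If the fraction of G decays with that time while Z grows evenly, the batch amount is multiplied by 0.463, which gives 6.25% for zeta, less than the forecast's figure. Theta's G enters a flask that holds its Z from the start, so I rank theta above zeta.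

The flasks give theta 17.7%, alpha 13.3%, zeta 4.25% and delta 6.29%, so theta leads.

    Z + G → D + J (k = 4.40 /M/s, Ea = 58.0 kJ/mol)
    D → X (k = 0.0130 /s, Ea = 95.0 kJ/mol)
    D + L → Q (k = 9.20 /M/s, Ea = 68.0 kJ/mol)
    2 G → E (k = 6.00 /M/s, Ea = 55.0 kJ/mol)
    (constants at 100 °C)

The forecast's number stands for the batch flask, alpha, whose X is 13.3% at 4.00 min and 13.8% at 40.0 min. Yet alpha's G, at 0.733% of its charge, is the limiting reagent, with Z still at 48.8%. Against the factor 0.463 from the working life of 1.66 min, zeta's loss of Z is 0.365 of alpha's. The neighbour is zeta with L cut to 1.2 mM; taking that life as independent of L, the same reckoning leaves its loss of Z unchanged. Its Z ends at 81.3%, as zeta's does at 81.3%, with Q at 7.05% and X at 9.82%.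

(The readings stem from a simulated flask with constants of no real substance, noise included.)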